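Disconnection of the C2–C3 bond of the chromanone (ring C) carries the whole plan. C2 is an unsubstituted methylene bound to O1 and sits 1,6 to C3 through C4, C4a and C8a, so it can start as the carbon of an aryl methyl ether. An α-aryl-α-diazoketone joining a 4-benzyloxy-2,6-dimethoxybenzoyl group (ring A) to the benzyloxychromene (ring B) is decomposed by a chiral dirhodium carboxylate. The carbene at C3 inserts into a C–H bond of an ortho methoxy group, which closes ring C, forms C2–C3 and sets the C3 stereocentre in one operation. A convergent ketone α-arylation and a diazo transfer give the precursor; one Lewis-acid step unmasks the three phenols.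

Key step: step 6

Assumption: 1-(4-hydroxy-2,6-dimethoxyphenyl)ethan-1-one (1) is taken as a catalogue compound; its two methoxy groups are equivalent, so either can deliver C2.

Step 1
Reactants: 1 1-(4-hydroxy-2,6-dimethoxyphenyl)ethan-1-one
Product: 2 1-[4-(benzyloxy)-2,6-dimethoxyphenyl]ethan-1-one
Conditions: BnBr, K2CO3, DMF, rt
Reagents that add atoms: benzyl bromide, BrCc1ccccc1
Why: Williamson etherification of the only free phenol, which is para to the acetyl group and therefore acidic; the ketone and the methyl ethers are inert to K2CO3.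

Step 2
Reactants: 3 2-(benzyloxy)phenol
Product: 4 2-(benzyloxy)-4-bromophenol
Conditions: NBS, MeCN, −20 °C to 0 °C, dark
Reagents that add atoms: N-bromosuccinimide, BrN1C(=O)CCC1=O
Why: Electrophilic aromatic bromination in which the free hydroxyl outranks the ether as director, so bromine should enter para to OH, as in the bromination of guaiacol to 4-bromoguaiacol.

Step 3
Reactants: 4 2-(benzyloxy)-4-bromophenol, 5 3-methylbut-2-enal
Product: 8 8-(benzyloxy)-6-bromo-2,2-dimethyl-2H-chromene, via benzodioxaborin 6 (not isolated), via ortho-quinone methide 7 (not isolated)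
Conditions: PhB(OH)2 (1 equiv, recovered), AcOH (cat.), toluene, reflux, Dean–Stark
Reagents that add atoms: none
Why: Phenylboronic acid-templated ortho-hydroxyalkylation of the phenol by the enal gives 6, which loses PhBO on heating to give 7, and oxa-6π electrocyclisation of 7 gives the 2H-chromene; 4 has a single free ortho position, so only one regioisomer can form.

Step 4
Reactants: 2 1-[4-(benzyloxy)-2,6-dimethoxyphenyl]ethan-1-one, 8 8-(benzyloxy)-6-bromo-2,2-dimethyl-2H-chromene
Product: 9 1-[4-(benzyloxy)-2,6-dimethoxyphenyl]-2-[8-(benzyloxy)-2,2-dimethyl-2H-chromen-6-yl]ethan-1-one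
Conditions: Pd2(dba)3 (2 mol%), Xantphos (4.5 mol%), NaOtBu, THF, 70 °C
Reagents that add atoms: none
Why: Pd-catalysed α-arylation of a ketone enolate (Buchwald–Hartwig type); the methyl group is the only enolisable site of 2, and the wide-bite-angle ligand together with the more acidic product, which rests as its enolate, should hold the reaction at monoarylation.

Step 5
Reactants: 9 1-[4-(benzyloxy)-2,6-dimethoxyphenyl]-2-[8-(benzyloxy)-2,2-dimethyl-2H-chromen-6-yl]ethan-1-one
Product: 10 1-[4-(benzyloxy)-2,6-dimethoxyphenyl]-2-[8-(benzyloxy)-2,2-dimethyl-2H-chromen-6-yl]-2-diazoethan-1-one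
Conditions: p-ABSA, DBU, MeCN, 0 °C to rt
Reagents that add atoms: 4-acetamidobenzenesulfonyl azide (p-ABSA), CC(=O)Nc1ccc(cc1)S(=O)(=O)N=[N+]=[N-]
Why: Regitz diazo transfer; the methylene of 9 is both benzylic and α to the ketone, so it should be acidic enough for direct transfer with DBU, as with other benzyl ketones.

Step 6
Reactants: 10 1-[4-(benzyloxy)-2,6-dimethoxyphenyl]-2-[8-(benzyloxy)-2,2-dimethyl-2H-chromen-6-yl]-2-diazoethan-1-one
Product: 11 (3S)-7-(benzyloxy)-3-[8-(benzyloxy)-2,2-dimethyl-2H-chromen-6-yl]-5-methoxy-2,3-dihydro-4H-chromen-4-one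
Conditions: Rh2(PTAD)4 (1 mol%, enantiomer giving 3S), CH2Cl2, 4 Å MS, 0 °C to rt, 10 added over 3 h (0.01 M)
Reagents that add atoms: none
Why: The catalyst, tetrakis[(1-adamantyl)(N-phthalimido)acetato]dirhodium (divalent rhodium), expels N2 from 10 to give a rhodium-bound aryl(aroyl)carbene at the future C3, which inserts into a C–H bond of one of the two equivalent ortho methoxy groups of ring A through a three-centre, hydride-transfer-like transition state, so that C2–C3 and C3–H form together (intramolecular rhodium-carbene C–H insertion). The closest known reaction type is the cyclisation of 2-alkoxyphenyl α-diazoketones to chroman-4-ones by C–H insertion next to the ether oxygen under chiral dirhodium carboxylates, supported by the known preference of aryl-substituted (donor/acceptor) carbenes for the primary C–H bonds of methyl ethers. Ring C closes by 1,6 C–H insertion, through a six-membered cyclic transition state made of the carbene carbon, C4, C4a, C8a, O1 and the methoxy carbon. C3 is the only new stereocentre and is set by the catalyst: the chiral carboxylate wall leaves one face of the carbene open to the C–H bond and the concerted insertion turns that facial choice directly into the C3 configuration; the sense of induction has to be confirmed in a first run. The step needs chemoselectivity for insertion over a five-membered oxonium ylide with Stevens methyl shift, over Wolff rearrangement and over bimolecular cyclopropanation of the chromene alkene or insertion into benzylic C–H bonds; the aryl donor tempers the carbene, the twisted 2,6-dimethoxybenzoyl group holds an O–CH3 next to the carbene carbon, ylide formation is reversible while methyl migrates poorly, and slow addition at high dilution starves the bimolecular paths. A neutral, base-free work-up should keep the acidic C3–H from epimerising.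

Step 7
Reactants: 11 (3S)-7-(benzyloxy)-3-[8-(benzyloxy)-2,2-dimethyl-2H-chromen-6-yl]-5-methoxy-2,3-dihydro-4H-chromen-4-one
Product: 12 (3S)-5,7-dihydroxy-3-(8-hydroxy-2,2-dimethyl-2H-chromen-6-yl)-2,3-dihydro-4H-chromen-4-one
Conditions: BCl3 (1 M in CH2Cl2, excess), C6HMe5, CH2Cl2, −78 °C then to 0 °C; cold pH 7 buffer quench
Reagents that add atoms: none
Why: Lewis-acid dealkylation: BCl3 with pentamethylbenzene as a non-Lewis-basic benzyl-cation scavenger should debenzylate both aryl benzyl ethers at −78 °C and, on warming, cleave the C5 methyl ether through the six-membered boron chelate with the C4 carbonyl; no base is present, so C3 and the chromene should survive a short exposure and a cold neutral quench.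

Compound list
1 | 1-(4-hydroxy-2,6-dimethoxyphenyl)ethan-1-one | CC(=O)c1c(OC)cc(O)cc1OC | starting material
2 | 1-[4-(benzyloxy)-2,6-dimethoxyphenyl]ethan-1-one | CC(=O)c1c(OC)cc(OCc2ccccc2)cc1OC | intermediate
3 | 2-(benzyloxy)phenol | Oc1ccccc1OCc1ccccc1 | starting material
4 | 2-(benzyloxy)-4-bromophenol | Oc1ccc(Br)cc1OCc1ccccc1 | intermediate
5 | 3-methylbut-2-enal | CC(C)=CC=O | starting material
6 | 8-(benzyloxy)-6-bromo-4-(2-methylprop-1-en-1-yl)-2-phenyl-4H-1,3,2-benzodioxaborinine | CC(C)=CC1OB(c2ccccc2)Oc2c(OCc3ccccc3)cc(Br)cc21 | intermediate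
7 | 2-(benzyloxy)-4-bromo-6-(3-methylbut-2-en-1-ylidene)cyclohexa-2,4-dien-1-one | O=C1C(OCc2ccccc2)=CC(Br)=CC1=CC=C(C)C | intermediate
8 | 8-(benzyloxy)-6-bromo-2,2-dimethyl-2H-chromene | CC1(C)C=Cc2cc(Br)cc(OCc3ccccc3)c2O1 | intermediate
9 | 1-[4-(benzyloxy)-2,6-dimethoxyphenyl]-2-[8-(benzyloxy)-2,2-dimethyl-2H-chromen-6-yl]ethan-1-one | COc1cc(OCc2ccccc2)cc(OC)c1C(=O)Cc3cc4C=CC(C)(C)Oc4c(OCc5ccccc5)c3 | intermediate
10 | 1-[4-(benzyloxy)-2,6-dimethoxyphenyl]-2-[8-(benzyloxy)-2,2-dimethyl-2H-chromen-6-yl]-2-diazoethan-1-one | COc1cc(OCc2ccccc2)cc(OC)c1C(=O)C(=[N+]=[N-])c3cc4C=CC(C)(C)Oc4c(OCc5ccccc5)c3 | intermediate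
11 | (3S)-7-(benzyloxy)-3-[8-(benzyloxy)-2,2-dimethyl-2H-chromen-6-yl]-5-methoxy-2,3-dihydro-4H-chromen-4-one | CC1(C)C=Cc2cc([C@H]3COc4cc(OCc5ccccc5)cc(OC)c4C3=O)cc(OCc6ccccc6)c2O1 | intermediate
12 | (3S)-5,7-dihydroxy-3-(8-hydroxy-2,2-dimethyl-2H-chromen-6-yl)-2,3-dihydro-4H-chromen-4-one (CNP0298948.1) | CC1(C)C=Cc2cc([C@H]3COc4cc(O)cc(O)c4C3=O)cc(O)c2O1 | target

Total step count: 7. Longest linear sequence: 6 steps (3 → 4 → 8 → 9 → 10 → 11 → 12).

Steps most likely to fail

1. Step 6. The rhodium carbene may be diverted by the lone pair of the neighbouring methoxy oxygen into a five-membered oxonium ylide that undergoes a Stevens methyl shift, or the C–H bond may add to both faces of the carbene with poor discrimination. The fallback uses known chemistry, sets out from 9 and comes back at 11. Chelation-controlled cleavage of one of the two ketone-flanking methyl ethers of 9 with MgI2·OEt2 (toluene, 80 °C) should give 1-[4-(benzyloxy)-2-hydroxy-6-methoxyphenyl]-2-[8-(benzyloxy)-2,2-dimethyl-2H-chromen-6-yl]ethan-1-one F1. Condensation with N,N-dimethylformamide dimethyl acetal (toluene, 100 °C; enaminone, then ring closure with loss of dimethylamine) should give the isoflavone 7-(benzyloxy)-3-[8-(benzyloxy)-2,2-dimethyl-2H-chromen-6-yl]-5-methoxy-4H-chromen-4-one F2. Asymmetric transfer hydrogenation with RuCl[(S,S)-TsDPEN](p-cymene), HCO2H/Et3N, EtOAc, 40 °C should reduce C2=C3 and then the ketone under dynamic kinetic resolution of the labile C3 centre. By analogy with aryl alkyl ketones the (S,S)-catalyst is expected to deliver the 4S carbinol, and hence the cis alcohol (3S,4S)-7-(benzyloxy)-3-[8-(benzyloxy)-2,2-dimethyl-2H-chromen-6-yl]-5-methoxy-3,4-dihydro-2H-chromen-4-ol F3. Dess–Martin periodinane (CH2Cl2, 0 °C) should then return 11 without touching C3. Where only the enantioselectivity of step 6 is at fault, the last two operations can be applied to scalemic 11 itself.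

2. Step 7. Lewis-acid-promoted enolisation at C3 (loss of configuration) or ionisation of the allylic aryl ether of the chromene may occur while the chelated methyl ether is cleaved at the higher temperature. The fallback sets out from 9 and comes back at 12: the protecting groups are exchanged before the stereocentre exists, so that the last unmasking needs only buffered fluoride. It still exposes the chromene to BCl3 once, but at a stage without a stereocentre. BCl3/C6HMe5 on 9 (CH2Cl2, −78 to 0 °C) should remove both benzyl groups and one ketone-flanking methyl group to give 1-(2,4-dihydroxy-6-methoxyphenyl)-2-(8-hydroxy-2,2-dimethyl-2H-chromen-6-yl)ethan-1-one F4. Silylation (TIPSCl, imidazole, DMAP, DMF, 50 °C) should give 1-{2-methoxy-4,6-bis[(triisopropylsilyl)oxy]phenyl}-2-{2,2-dimethyl-8-[(triisopropylsilyl)oxy]-2H-chromen-6-yl}ethan-1-one F5. Diazo transfer as in step 5 should give 2-diazo-1-{2-methoxy-4,6-bis[(triisopropylsilyl)oxy]phenyl}-2-{2,2-dimethyl-8-[(triisopropylsilyl)oxy]-2H-chromen-6-yl}ethan-1-one F6. The C–H insertion of step 6 then goes into the only remaining methoxy group, since the flanking silyl ether offers no C–H bond next to oxygen, and should give (3S)-5,7-bis[(triisopropylsilyl)oxy]-3-{2,2-dimethyl-8-[(triisopropylsilyl)oxy]-2H-chromen-6-yl}-2,3-dihydro-4H-chromen-4-one F7. TBAF/AcOH (THF, 0 °C) should then give 12.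

3. Step 3. The ortho-hydroxyalkylation may be slow, because the free ortho position is activated only by the hydroxyl group (it is meta to both Br and OBn), and the enal may be lost to self-condensation. The fallback sets out from 4 and comes back at 8. O-Alkylation with 3-chloro-3-methylbut-1-yne (CuCl2 cat., DBU, MeCN, 0 °C) should give the aryl propargyl ether 2-(benzyloxy)-4-bromo-1-[(2-methylbut-3-yn-2-yl)oxy]benzene F8. Heating (N,N-diethylaniline, 180 °C) should then bring about aromatic propargyl Claisen rearrangement to the free ortho position, 1,5-H shift and oxa-6π electrocyclisation to 8.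

Further compounds
F1 | step 6 | 1-[4-(benzyloxy)-2-hydroxy-6-methoxyphenyl]-2-[8-(benzyloxy)-2,2-dimethyl-2H-chromen-6-yl]ethan-1-one | COc1cc(OCc2ccccc2)cc(O)c1C(=O)Cc3cc4C=CC(C)(C)Oc4c(OCc5ccccc5)c3
F2 | step 6 | 7-(benzyloxy)-3-[8-(benzyloxy)-2,2-dimethyl-2H-chromen-6-yl]-5-methoxy-4H-chromen-4-one | CC1(C)C=Cc2cc(C3=COc4cc(OCc5ccccc5)cc(OC)c4C3=O)cc(OCc6ccccc6)c2O1
F3 | step 6 | (3S,4S)-7-(benzyloxy)-3-[8-(benzyloxy)-2,2-dimethyl-2H-chromen-6-yl]-5-methoxy-3,4-dihydro-2H-chromen-4-ol | CC1(C)C=Cc2cc([C@H]3COc4cc(OCc5ccccc5)cc(OC)c4[C@H]3O)cc(OCc6ccccc6)c2O1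
F4 | step 7 | 1-(2,4-dihydroxy-6-methoxyphenyl)-2-(8-hydroxy-2,2-dimethyl-2H-chromen-6-yl)ethan-1-one | COc1cc(O)cc(O)c1C(=O)Cc2cc3C=CC(C)(C)Oc3c(O)c2
F5 | step 7 | 1-{2-methoxy-4,6-bis[(triisopropylsilyl)oxy]phenyl}-2-{2,2-dimethyl-8-[(triisopropylsilyl)oxy]-2H-chromen-6-yl}ethan-1-one | COc1cc(O[Si](C(C)C)(C(C)C)C(C)C)cc(O[Si](C(C)C)(C(C)C)C(C)C)c1C(=O)Cc2cc3C=CC(C)(C)Oc3c(O[Si](C(C)C)(C(C)C)C(C)C)c2
F6 | step 7 | 2-diazo-1-{2-methoxy-4,6-bis[(triisopropylsilyl)oxy]phenyl}-2-{2,2-dimethyl-8-[(triisopropylsilyl)oxy]-2H-chromen-6-yl}ethan-1-one | COc1cc(O[Si](C(C)C)(C(C)C)C(C)C)cc(O[Si](C(C)C)(C(C)C)C(C)C)c1C(=O)C(=[N+]=[N-])c2cc3C=CC(C)(C)Oc3c(O[Si](C(C)C)(C(C)C)C(C)C)c2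
F7 | step 7 | (3S)-5,7-bis[(triisopropylsilyl)oxy]-3-{2,2-dimethyl-8-[(triisopropylsilyl)oxy]-2H-chromen-6-yl}-2,3-dihydro-4H-chromen-4-one | CC1(C)C=Cc2cc([C@H]3COc4cc(O[Si](C(C)C)(C(C)C)C(C)C)cc(O[Si](C(C)C)(C(C)C)C(C)C)c4C3=O)cc(O[Si](C(C)C)(C(C)C)C(C)C)c2O1
F8 | step 3 | 2-(benzyloxy)-4-bromo-1-[(2-methylbut-3-yn-2-yl)oxy]benzene | C#CC(C)(C)Oc1ccc(Br)cc1OCc1ccccc1
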